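Ring A (C1–C5 and C10, drimane locants) is cut at C2–C3 and C4–C5. The carbinol carbon C3 and the gem-dimethyl carbon C4 are the two carbons of dimethylketene; C2, C1, C10 (with its methyl) and C5 are the terminal 1,3-diene of an acyclic trienyl isofraxidin ether made from geranyl bromide. A Lewis-acid-promoted formal [4+2] cycloaddition joins the electrophilic ketene carbon to C2 and the enolate carbon to C5 in one operation, giving a monocyclic ring A ketone. Catalyst-controlled reduction then sets C3, and a proton-initiated cation–olefin cyclization onto the ring A alkene closes ring B (C9–C10) with trans fusion.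

Key step: step 5

Remark: locants are the drimane ones (ring A = C1, C2, C3, C4, C5, C10; ring B = C5 to C10; C11 = OCH2 on C9). Isofraxidin and geranyl bromide are taken as commercial. C5 is formed racemic in step 5 and its configuration is selected in step 6, so at most half of the material from step 5 can be carried on.

Step 1
Reactants: 1 isofraxidin; 2 geranyl bromide
Product: 3 7-O-geranylisofraxidin
Conditions: K2CO3, acetone, reflux
Reagents that add atoms: none
Why: Williamson ether synthesis; the acidic 7-OH phenoxide should displace the primary allylic bromide by SN2 without touching the E alkene.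

Step 2
Reactants: 3
Product: 4 (2E,6E)-8-hydroxygeranyl ether of isofraxidin
Conditions: SeO2 (0.3 equiv), t-BuOOH, salicylic acid (cat.), CH2Cl2, 23 °C
Reagents that add atoms: tert-butyl hydroperoxide CC(C)(C)OO
Why: Riley-type catalytic allylic oxidation (ene reaction, then [2,3]-shift) should attack the E-methyl of the terminal, most electron-rich trisubstituted alkene and give the E allylic alcohol; any over-oxidized aldehyde 5 can be combined after step 3.

Step 3
Reactants: 4
Product: 5 (2E,6E)-enal
Conditions: activated MnO2, CH2Cl2, 23 °C
Reagents that add atoms: none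
Why: Selective allylic alcohol oxidation on MnO2 should give the enal without isomerizing the E alkene or touching the coumarin.

Step 4
Reactants: 5
Product: 6 (2E,6E)-3,7-dimethylnona-2,6,8-trienyl ether of isofraxidin
Conditions: Ph3PCH3Br, KN(SiMe3)2, THF, −78 → 0 °C
Reagents that add atoms: methyltriphenylphosphonium bromide C[P+](c1ccccc1)(c1ccccc1)c1ccccc1.[Br-]
Why: Wittig methylenation of the enal should give the terminal E 1,3-diene (C2=C1–C10=C5); one equivalent of ylide at low temperature should prefer the aldehyde over the coumarin lactone.

Step 5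
Reactants: 6 trienyl ether; 7 isobutyryl chloride
Product: 10 racemic ring A cyclohexenone, via dimethylketene 8 (not isolated), via vinylcyclobutanone 9 (not isolated)
Conditions: 7, Et3N, CH2Cl2, 23 °C; then 6, EtAlCl2 (3 equiv), −78 → 0 °C; cold aqueous HCl work-up
Reagents that add atoms: none
Why: Proposed new method: dehydrochlorination of 7 gives dimethylketene 8, whose carbonyl carbon (C3), activated by EtAlCl2, is attacked by the unsubstituted diene terminus C2 to give an aluminium enolate tethered to a 1,3-dialkyl-2-methylallyl cation; kinetic collapse at C1 gives vinylcyclobutanone 9, which should reopen under the Lewis acid and close at C5 to the strain-free cyclohex-3-enone 10 (stepwise formal [4+2], ionic 1,3-shift). The closest known reaction types are the Lewis-acid-promoted ketene–alkene [2+2] cycloaddition, the vinylcyclobutane-to-cyclohexene rearrangement and the Lewis-acid opening of donor-substituted cyclobutanones to 1,4-zwitterions that undergo [4+2] annulation. Ring A closes by six-membered recombination of the enolate carbon C4 with the allyl-cation terminus C5 after a reversible four-membered closure at C1, which needs the s-cis diene conformer that the E alkene allows and leaves the ring alkene at C1=C10. The only new stereocenter, C5, is not controlled here, so 10 forms as a racemate and its configuration is selected in step 6. The step needs site selectivity for the conjugated diene over the C8=C9 alkene and the coumarin (the terminal diene CH2 is the most nucleophilic and least hindered π carbon), regioselectivity (ketene carbonyl carbon to C2, fixed by polarity and by formation of the more substituted allyl cation) and six- over four-membered ring formation (driven by strain release on warming).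

Step 6
Reactants: 10 racemic ring A cyclohexenone
Product: 11 (3S,5R)-cis hydroxy cyclohexene
Conditions: (R)-2-methyl-CBS-oxazaborolidine (0.2 equiv), catecholborane, toluene, −78 → −40 °C; chromatography on SiO2
Reagents that add atoms: none
Why: Corey–Bakshi–Shibata reduction; the catalyst should tell the quaternary C4 flank from the C2 methylene flank and deliver hydride to the same carbonyl face of both enantiomers of 10, setting C3 as S, so the (5R) enantiomer gives cis alcohol 11 and the (5S) enantiomer gives its trans C5 epimer, which is removed by chromatography.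

Step 7
Reactants: 11 (3S,5R)-cis hydroxy cyclohexene
Product: 12 target
Conditions: FSO3H (5 equiv), 2-nitropropane, −78 °C; then Et3N
Reagents that add atoms: none
Why: Proton-initiated cation–olefin cyclization (Stork–Eschenmoser-type closure of a monocyclic precursor): Markovnikov protonation of C1=C10 at C1 gives the tertiary C10 cation, 6-endo attack by C9 of the E C8=C9 alkene through a chair transition state with the C5 side chain equatorial should set the trans ring fusion (C10 methyl anti to H5) and the equatorial C11 at C9, and loss of H7 from the C8 cation gives the C7=C8 alkene, while the protonated hydroxyl and coumarin carbonyl stay non-nucleophilic in the superacid.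

Compound list
1 | isofraxidin (7-hydroxy-6,8-dimethoxy-2H-chromen-2-one) | COc1cc2ccc(=O)oc2c(OC)c1O | starting material
2 | geranyl bromide ((2E)-1-bromo-3,7-dimethylocta-2,6-diene) | CC(C)=CCC/C(C)=C/CBr | starting material
3 | 7-{[(2E)-3,7-dimethylocta-2,6-dien-1-yl]oxy}-6,8-dimethoxy-2H-chromen-2-one | CC(C)=CCC/C(C)=C/COc1c(OC)cc2ccc(=O)oc2c1OC | intermediate
4 | 7-{[(2E,6E)-8-hydroxy-3,7-dimethylocta-2,6-dien-1-yl]oxy}-6,8-dimethoxy-2H-chromen-2-one | OC/C(C)=C/CC/C(C)=C/COc1c(OC)cc2ccc(=O)oc2c1OC | intermediate
5 | (2E,6E)-8-[(6,8-dimethoxy-2-oxo-2H-chromen-7-yl)oxy]-2,6-dimethylocta-2,6-dienal | O=C/C(C)=C/CC/C(C)=C/COc1c(OC)cc2ccc(=O)oc2c1OC | intermediate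
6 | 7-{[(2E,6E)-3,7-dimethylnona-2,6,8-trien-1-yl]oxy}-6,8-dimethoxy-2H-chromen-2-one | C=C/C(C)=C/CC/C(C)=C/COc1c(OC)cc2ccc(=O)oc2c1OC | intermediate
7 | isobutyryl chloride (2-methylpropanoyl chloride) | CC(C)C(Cl)=O | starting material
8 | dimethylketene | CC(C)=C=O | intermediate
9 | racemic 7-{[(2E,6E)-7-(2,2-dimethyl-3-oxocyclobutyl)-3-methylocta-2,6-dien-1-yl]oxy}-6,8-dimethoxy-2H-chromen-2-one | O=C1CC(/C(C)=C/CC/C(C)=C/COc2c(OC)cc3ccc(=O)oc3c2OC)C1(C)C | intermediate
10 | racemic 7-{[(2E)-3-methyl-5-(2,6,6-trimethyl-5-oxocyclohex-2-en-1-yl)pent-2-en-1-yl]oxy}-6,8-dimethoxy-2H-chromen-2-one | O=C1CC=C(C)C(CC/C(C)=C/COc2c(OC)cc3ccc(=O)oc3c2OC)C1(C)C | intermediate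
11 | 7-{[(2E)-5-[(1R,5S)-5-hydroxy-2,6,6-trimethylcyclohex-2-en-1-yl]-3-methylpent-2-en-1-yl]oxy}-6,8-dimethoxy-2H-chromen-2-one (drimane locants 3S,5R) | O[C@H]1CC=C(C)[C@@H](CC/C(C)=C/COc2c(OC)cc3ccc(=O)oc3c2OC)C1(C)C | intermediate
12 | 7-{[(1S,4aR,6S,8aS)-6-hydroxy-2,5,5,8a-tetramethyl-1,4,4a,5,6,7,8,8a-octahydronaphthalen-1-yl]methoxy}-6,8-dimethoxy-2H-chromen-2-one | COc1cc2ccc(=O)oc2c(OC)c1OC[C@H]1C(C)=CC[C@H]2C(C)(C)[C@@H](O)CC[C@]12C | target

Total step count: 7. Longest linear sequence: 7 steps (from 1 and 2).

Steps most likely to fail

Step 5 (Proposed new method). The cycloaddition may stop at the four-membered ring, the Lewis acid may ionize the allylic aryl ether, or the β,γ-enone may slip into conjugation during work-up. The fallback sets out from 6 and 7 and separates the two events with known chemistry: a thermal, uncatalysed ketene–alkene [2+2] cycloaddition (8 from 7 and Et3N, toluene, 80 °C, sealed tube) to isolate cyclobutanone 9, then a thermal vinylcyclobutane-to-cyclohexene [1,3] rearrangement (o-dichlorobenzene, 180 °C), helped by the α-keto and allylic termini of the breaking bond. It comes back to the route at 10 and makes no compound beyond those listed (F0).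

Step 7. The side-chain alkene may be protonated in competition with the ring alkene, the C10 cation may be captured by the C3 hydroxyl as an oxygen bridge, the allylic aryl ether may ionize, or the final proton loss may give the wrong alkene position. The fallback sets out from 11 and swaps the order of ring closure and carbinol formation: Dess–Martin oxidation to the (R)-configured monocyclic ketone F1, the same FSO3H cyclization on this ketone (no nucleophilic oxygen at C3) to the trans-fused bicyclic ketone F2, then NaBH4 in MeOH at 0 °C, where axial hydride delivery to the 4,4-dimethyl-3-ketone should give the equatorial 3β-alcohol. It comes back to the route at 12.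

Step 6. Catalyst control may be eroded by the remote C5 stereocenter, and the two flexible monocyclic diastereomers may separate poorly. The fallback sets out from 10 and moves the stereochemical sorting to the rigid decalin stage: the same reduction is run without separation, and the mixture of 11 and its C5 epimer, the trans hydroxy cyclohexene F3, is carried through the step 7 cyclization. Product 12 (equatorial hydroxyl) is then separated from the diastereomeric decalin F4 (axial hydroxyl on the enantiomeric skeleton). It comes back to the route at 12.

Further compounds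
F0 | step 5 | none | none
F1 | step 7 | 7-{[(2E)-3-methyl-5-[(1R)-2,6,6-trimethyl-5-oxocyclohex-2-en-1-yl]pent-2-en-1-yl]oxy}-6,8-dimethoxy-2H-chromen-2-one | O=C1CC=C(C)[C@@H](CC/C(C)=C/COc2c(OC)cc3ccc(=O)oc3c2OC)C1(C)C
F2 | step 7 | 7-{[(1S,4aR,8aS)-2,5,5,8a-tetramethyl-6-oxo-1,4,4a,5,6,7,8,8a-octahydronaphthalen-1-yl]methoxy}-6,8-dimethoxy-2H-chromen-2-one | COc1cc2ccc(=O)oc2c(OC)c1OC[C@H]1C(C)=CC[C@H]2C(C)(C)C(=O)CC[C@]12C
F3 | step 6 | 7-{[(2E)-5-[(1S,5S)-5-hydroxy-2,6,6-trimethylcyclohex-2-en-1-yl]-3-methylpent-2-en-1-yl]oxy}-6,8-dimethoxy-2H-chromen-2-one | O[C@H]1CC=C(C)[C@H](CC/C(C)=C/COc2c(OC)cc3ccc(=O)oc3c2OC)C1(C)C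
F4 | step 6 | 7-{[(1R,4aS,6S,8aR)-6-hydroxy-2,5,5,8a-tetramethyl-1,4,4a,5,6,7,8,8a-octahydronaphthalen-1-yl]methoxy}-6,8-dimethoxy-2H-chromen-2-one | COc1cc2ccc(=O)oc2c(OC)c1OC[C@@H]1C(C)=CC[C@@H]2C(C)(C)[C@@H](O)CC[C@@]12C
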